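**Strategy.** Ring C of the flavanone is disconnected at its aryl ether bond. The ring oxygen O1 sits between the stereogenic benzylic carbon C2 and the aromatic carbon C8a of ring A, so closing ring C at O1–C8a leaves every bond to C2 intact. A palladium-catalysed intramolecular etherification of the C8a triflate by the (S)-configured C2 hydroxyl does this in one operation and carries the C2 configuration into the target. The precursor is a 1,3-diarylpropane-1,3-diol derivative with the C4 oxygen silylated, so that the C2 hydroxyl is the only alkoxide available. C2 is set by asymmetric transfer hydrogenation directly before the closure, and C4 is oxidised to the ketone afterwards.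

Key step: step 9

Remark: C4 is formed without control in step 6 and is carried as both epimers (written RS), since it becomes the carbonyl carbon in step 11; compounds 1, 2 and 8 are taken as catalogue chemicals.

Step 1
Reactants: 1 2-hydroxy-4,6-dimethoxybenzaldehyde; 2 3-chloro-3-methylbut-1-yne
Product: 3 4,6-dimethoxy-2-[(2-methylbut-3-yn-2-yl)oxy]benzaldehyde
Conditions: CuCl2·2H2O (cat.), DBU, MeCN, 0 °C to rt
Reagents that add atoms: none
Why: Copper-catalysed propargylic etherification, in which the copper acetylide of 2 ionises to a copper allenylidene that the DBU phenoxide of 1 captures at the tertiary carbon, which makes up for the low nucleophilicity of the hydrogen-bonded phenol.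

Step 2
Reactants: 3 4,6-dimethoxy-2-[(2-methylbut-3-yn-2-yl)oxy]benzaldehyde
Product: 4 4,6-dimethoxy-2-[(2-methylbut-3-en-2-yl)oxy]benzaldehyde
Conditions: H2 (1 atm), Pd/CaCO3 poisoned with Pb(OAc)2, quinoline, EtOAc, rt
Reagents that add atoms: none
Why: Lindlar semihydrogenation should add one equivalent of hydrogen to the terminal alkyne and stop at the alkene on the poisoned surface, leaving the aldehyde and the aryl ether alone.

Step 3
Reactants: 4 4,6-dimethoxy-2-[(2-methylbut-3-en-2-yl)oxy]benzaldehyde
Product: 6 2-hydroxy-4,6-dimethoxy-3-(3-methylbut-2-enyl)benzaldehyde, via ortho-dienone 5 (not isolated)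
Conditions: PhNEt2, 120 °C
Reagents that add atoms: none
Why: Aromatic Claisen rearrangement, whose [3,3] shift moves the allyl unit with transposition to C3, the only free ortho carbon, turning the 1,1-dimethylallyl ether into the linear prenyl group before dienone 5 tautomerises to the hydrogen-bonded phenol (its sp3 centre is transient).

Step 4
Reactants: 6 2-hydroxy-4,6-dimethoxy-3-(3-methylbut-2-enyl)benzaldehyde
Product: 7 2-formyl-3,5-dimethoxy-6-(3-methylbut-2-enyl)phenyl trifluoromethanesulfonate
Conditions: Tf2O, pyridine, CH2Cl2, 0 °C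
Reagents that add atoms: trifluoromethanesulfonic anhydride, O=S(=O)(OS(=O)(=O)C(F)(F)F)C(F)(F)F
Why: O-Sulfonylation of the phenol under pyridine buffering turns the future O1 position into the aryl electrophile for ring closure and is compatible with the aldehyde and the trisubstituted alkene at this temperature.

Step 5
Reactants: 8 1-(3-hydroxy-4-methoxyphenyl)ethanone
Product: 9 1-[4-methoxy-3-(methoxymethoxy)phenyl]ethanone
Conditions: MOMCl, i-Pr2NEt, CH2Cl2, 0 °C to rt
Reagents that add atoms: chloromethyl methyl ether, COCCl
Why: O-Alkylation of the phenol to its methoxymethyl acetal, a group that is stable to enolate, silyl triflate, hydride transfer, palladium and fluoride and leaves under acid at the flavanone stage.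

Step 6
Reactants: 9 1-[4-methoxy-3-(methoxymethoxy)phenyl]ethanone; 7 2-formyl-3,5-dimethoxy-6-(3-methylbut-2-enyl)phenyl trifluoromethanesulfonate
Product: 11 rac-3-hydroxy-1-[4-methoxy-3-(methoxymethoxy)phenyl]-3-[4,6-dimethoxy-3-(3-methylbut-2-enyl)-2-(trifluoromethanesulfonyloxy)phenyl]propan-1-one, via lithium enolate 10 (not isolated)
Conditions: LiN(i-Pr)2, THF, −78 °C; then 7; AcOH quench at −78 °C
Reagents that add atoms: none
Why: Directed aldol addition of a preformed lithium enolate to a non-enolisable aldehyde, kept at −78 °C and quenched cold to suppress retro-aldol and dehydration; the new carbinol centre (the later C4) forms without control, which is immaterial.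

Step 7
Reactants: 11 rac-3-hydroxy-1-[4-methoxy-3-(methoxymethoxy)phenyl]-3-[4,6-dimethoxy-3-(3-methylbut-2-enyl)-2-(trifluoromethanesulfonyloxy)phenyl]propan-1-one
Product: 12 rac-3-(tert-butyldimethylsilyloxy)-1-[4-methoxy-3-(methoxymethoxy)phenyl]-3-[4,6-dimethoxy-3-(3-methylbut-2-enyl)-2-(trifluoromethanesulfonyloxy)phenyl]propan-1-one
Conditions: TBSOTf, 2,6-lutidine, CH2Cl2, −78 to 0 °C (crude 11 used directly)
Reagents that add atoms: tert-butyldimethylsilyl trifluoromethanesulfonate, CC(C)(C)[Si](C)(C)OS(=O)(=O)C(F)(F)F
Why: Silylation of the only hydroxyl with a silyl triflate and a hindered pyridine base blocks dehydration to the chalcone and keeps the C4 oxygen masked through steps 8 and 9.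

Step 8
Reactants: 12 rac-3-(tert-butyldimethylsilyloxy)-1-[4-methoxy-3-(methoxymethoxy)phenyl]-3-[4,6-dimethoxy-3-(3-methylbut-2-enyl)-2-(trifluoromethanesulfonyloxy)phenyl]propan-1-one
Product: 13 (1S,3RS)-3-(tert-butyldimethylsilyloxy)-1-[4-methoxy-3-(methoxymethoxy)phenyl]-3-[4,6-dimethoxy-3-(3-methylbut-2-enyl)-2-(trifluoromethanesulfonyloxy)phenyl]propan-1-ol
Conditions: RuCl[(S,S)-TsDPEN](p-cymene) (cat.), HCO2H/Et3N (5:2), EtOAc, 30 °C
Reagents that add atoms: none
Why: Noyori–Ikariya asymmetric transfer hydrogenation, in which the (S,S)-configured ruthenium amido hydride delivers hydride and proton to the Re face of the aryl ketone through its CH–π-organised six-membered transition state, so the catalyst alone sets C1 (the later C2) as S regardless of the remote silyloxy centre, without touching the alkene or the triflate.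

Step 9
Reactants: 13 (1S,3RS)-3-(tert-butyldimethylsilyloxy)-1-[4-methoxy-3-(methoxymethoxy)phenyl]-3-[4,6-dimethoxy-3-(3-methylbut-2-enyl)-2-(trifluoromethanesulfonyloxy)phenyl]propan-1-ol
Product: 14 (2S,4RS)-4-(tert-butyldimethylsilyloxy)-5,7-dimethoxy-2-[4-methoxy-3-(methoxymethoxy)phenyl]-8-(3-methylbut-2-enyl)chromane
Conditions: Pd(OAc)2 (cat.), 2-(di-tert-butylphosphino)-1,1'-binaphthyl, Cs2CO3, toluene, 80 °C
Reagents that add atoms: none
Why: Pd(OAc)2 is reduced in the flask to a monophosphine zerovalent palladium species, which undergoes oxidative addition at the C8a–OTf bond; the C2 hydroxyl then coordinates, loses its proton to Cs2CO3, and the resulting seven-membered oxapalladacycle releases ring C by carbon–oxygen reductive elimination, creating O1–C8a. The closest known reaction type is the Buchwald–Hartwig-type intramolecular etherification of aryl halides and sulfonates with secondary alcohols that gives chromans. Ring C closes as a six-membered ring by delivery of O1 to the ring A carbon C8a, formally a 6-exo closure at the arene through the seven-membered palladacycle. No stereocentre is formed, and C2 is a spectator: only its O–H bond and the aryl carbon are engaged, so the (S) configuration passes through unchanged. The step needs C–O bond formation to win over β-hydride loss from the palladium alkoxide and needs the triflate to react at carbon and not at sulfur; the steric pressure of the di-tert-butyl biaryl phosphine provides the first. The silyl ether on the C4 oxygen provides the second, because a free benzylic alkoxide ortho to the triflate could take over the triflyl group or form a five-membered palladium chelate, while the MOM ether keeps the ring B phenol from competing as an aryloxide.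

Step 10
Reactants: 14 (2S,4RS)-4-(tert-butyldimethylsilyloxy)-5,7-dimethoxy-2-[4-methoxy-3-(methoxymethoxy)phenyl]-8-(3-methylbut-2-enyl)chromane
Product: 15 (2S,4RS)-5,7-dimethoxy-2-[4-methoxy-3-(methoxymethoxy)phenyl]-8-(3-methylbut-2-enyl)chroman-4-ol
Conditions: Bu4NF, THF, rt; aqueous work-up
Reagents that add atoms: none
Why: Fluoride-induced desilylation, driven by Si–F bond formation, frees the C4 hydroxyl in a non-acidic medium that avoids ionisation of the acid-labile 5,7-dimethoxyflavan-4-ol and leaves the MOM ether alone.

Step 11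
Reactants: 15 (2S,4RS)-5,7-dimethoxy-2-[4-methoxy-3-(methoxymethoxy)phenyl]-8-(3-methylbut-2-enyl)chroman-4-ol
Product: 16 (2S)-5,7-dimethoxy-2-[4-methoxy-3-(methoxymethoxy)phenyl]-8-(3-methylbut-2-enyl)chroman-4-one
Conditions: Dess–Martin periodinane, NaHCO3, CH2Cl2, 0 °C to rt
Reagents that add atoms: none
Why: Dess–Martin oxidation of the benzylic secondary alcohol (ligand exchange at hypervalent iodine, then internal elimination) should bring both C4 epimers to one ketone, and the buffered, base-free medium leaves C2, the prenyl group and the acetal untouched.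

Step 12
Reactants: 16 (2S)-5,7-dimethoxy-2-[4-methoxy-3-(methoxymethoxy)phenyl]-8-(3-methylbut-2-enyl)chroman-4-one
Product: 17 (2S)-2-(3-hydroxy-4-methoxyphenyl)-5,7-dimethoxy-8-(3-methylbut-2-enyl)chroman-4-one
Conditions: HCl (2 M in MeOH), rt
Reagents that add atoms: none
Why: Acid-catalysed methanolysis of the MOM acetal frees the 3'-phenol without forming a phenoxide or enolate, so the retro-oxa-Michael ring opening that would racemise C2 is avoided, and the prenyl group has no neighbouring hydroxyl to cyclise onto.

**Compound list**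

1 | 2-hydroxy-4,6-dimethoxybenzaldehyde | O=Cc1c(O)cc(OC)cc1OC | starting material
2 | 3-chloro-3-methylbut-1-yne | CC(C)(Cl)C#C | starting material
3 | 4,6-dimethoxy-2-[(2-methylbut-3-yn-2-yl)oxy]benzaldehyde | O=Cc1c(OC(C)(C)C#C)cc(OC)cc1OC | intermediate
4 | 4,6-dimethoxy-2-[(2-methylbut-3-en-2-yl)oxy]benzaldehyde | O=Cc1c(OC(C)(C)C=C)cc(OC)cc1OC | intermediate
5 | 2-formyl-3,5-dimethoxy-6-(3-methylbut-2-enyl)cyclohexa-2,4-dien-1-one (racemic at C6, not isolated) | O=CC1=C(OC)C=C(OC)C(CC=C(C)C)C1=O | intermediate
6 | 2-hydroxy-4,6-dimethoxy-3-(3-methylbut-2-enyl)benzaldehyde | O=Cc1c(O)c(CC=C(C)C)c(OC)cc1OC | intermediate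
7 | 2-formyl-3,5-dimethoxy-6-(3-methylbut-2-enyl)phenyl trifluoromethanesulfonate | O=Cc1c(OS(=O)(=O)C(F)(F)F)c(CC=C(C)C)c(OC)cc1OC | intermediate
8 | 1-(3-hydroxy-4-methoxyphenyl)ethanone | CC(=O)c1ccc(OC)c(O)c1 | starting material
9 | 1-[4-methoxy-3-(methoxymethoxy)phenyl]ethanone | CC(=O)c1ccc(OC)c(OCOC)c1 | intermediate
10 | lithium 1-[4-methoxy-3-(methoxymethoxy)phenyl]ethenolate (not isolated) | [Li+].[O-]C(=C)c1ccc(OC)c(OCOC)c1 | intermediate
11 | rac-3-hydroxy-1-[4-methoxy-3-(methoxymethoxy)phenyl]-3-[4,6-dimethoxy-3-(3-methylbut-2-enyl)-2-(trifluoromethanesulfonyloxy)phenyl]propan-1-one | COCOc1cc(C(=O)CC(O)c2c(OC)cc(OC)c(CC=C(C)C)c2OS(=O)(=O)C(F)(F)F)ccc1OC | intermediate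
12 | rac-3-(tert-butyldimethylsilyloxy)-1-[4-methoxy-3-(methoxymethoxy)phenyl]-3-[4,6-dimethoxy-3-(3-methylbut-2-enyl)-2-(trifluoromethanesulfonyloxy)phenyl]propan-1-one | COCOc1cc(C(=O)CC(O[Si](C)(C)C(C)(C)C)c2c(OC)cc(OC)c(CC=C(C)C)c2OS(=O)(=O)C(F)(F)F)ccc1OC | intermediate
13 | (1S,3RS)-3-(tert-butyldimethylsilyloxy)-1-[4-methoxy-3-(methoxymethoxy)phenyl]-3-[4,6-dimethoxy-3-(3-methylbut-2-enyl)-2-(trifluoromethanesulfonyloxy)phenyl]propan-1-ol (ring-closure precursor; C1 is the later C2, C3 the later C4, both C3 epimers) | COCOc1cc([C@@H](O)CC(O[Si](C)(C)C(C)(C)C)c2c(OC)cc(OC)c(CC=C(C)C)c2OS(=O)(=O)C(F)(F)F)ccc1OC | intermediate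
14 | (2S,4RS)-4-(tert-butyldimethylsilyloxy)-5,7-dimethoxy-2-[4-methoxy-3-(methoxymethoxy)phenyl]-8-(3-methylbut-2-enyl)chromane (O-silylated flavan-4-ol, both C4 epimers) | COCOc1cc([C@@H]2CC(O[Si](C)(C)C(C)(C)C)c3c(OC)cc(OC)c(CC=C(C)C)c3O2)ccc1OC | intermediate
15 | (2S,4RS)-5,7-dimethoxy-2-[4-methoxy-3-(methoxymethoxy)phenyl]-8-(3-methylbut-2-enyl)chroman-4-ol (both C4 epimers) | COCOc1cc([C@@H]2CC(O)c3c(OC)cc(OC)c(CC=C(C)C)c3O2)ccc1OC | intermediate
16 | (2S)-5,7-dimethoxy-2-[4-methoxy-3-(methoxymethoxy)phenyl]-8-(3-methylbut-2-enyl)chroman-4-one | COCOc1cc([C@@H]2CC(=O)c3c(OC)cc(OC)c(CC=C(C)C)c3O2)ccc1OC | intermediate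
17 | (2S)-2-(3-hydroxy-4-methoxyphenyl)-5,7-dimethoxy-8-(3-methylbut-2-enyl)chroman-4-one | COc1ccc([C@@H]2CC(=O)c3c(OC)cc(OC)c(CC=C(C)C)c3O2)cc1O | target

**Step count.** Total: 12 steps. Longest linear sequence: 11 steps (steps 1–4, then 6–12); the ring B branch is step 5.

**Steps most likely to fail**

1. Step 9 (ring closure). Oxidative addition at the doubly ortho-substituted, electron-rich triflate may be slow. Carbonate or alkoxide may attack the sulfonate at sulfur and strip the triflate. β-Hydride loss from the palladium alkoxide may oxidise the C2 carbinol and reduce the arene. The silyl group may wander from the C4 oxygen to the C2 oxygen under base. The fallback closes ring C at the other C–O bond (C2–O1) by a Mitsunobu reaction with inversion. It sets out from 12: transfer hydrogenation with the enantiomeric catalyst RuCl[(R,R)-TsDPEN](p-cymene) should give the (1R,3RS)-silyloxy alcohol F1. Et4NOH in dioxane at rt then cleaves the aryl triflate to the (1R,3RS)-silyloxy phenol F2. PPh3 and DIAD in THF at 0 °C let the phenol oxygen displace the activated C2 hydroxyl with inversion, which should give 14, where the route is rejoined; some loss of enantiopurity by ionisation of the 4-methoxybenzylic centre is the point to watch there.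

2. Step 6 (aldol). The lithium aldolate of the hindered, electron-rich aldehyde may revert to its components. Water may be lost to the chalcone on work-up. Enolate or aldolate oxygen may attack the neighbouring triflate at sulfur. The fallback is a non-basic Mukaiyama aldol setting out from 9: TBSOTf and Et3N in CH2Cl2 give the tert-butyldimethylsilyl enol ether F3, and BF3·OEt2-mediated addition of it to 7 in CH2Cl2 at −78 °C, followed by aqueous work-up, returns to the route at 11.

3. Step 1 (propargyl ether). O-Alkylation of the hydrogen-bonded phenol may be sluggish, and the tertiary chloride may eliminate to the enyne instead of substituting. The fallback replaces the alkyne route by π-allylpalladium chemistry setting out from 1: tert-butyl 2-methylbut-3-en-2-yl carbonate with Pd(PPh3)4 in THF at 0 °C should deliver the tertiary allyl ether by decarboxylative Tsuji–Trost etherification at the more substituted allyl terminus. This returns to the route at 4, makes step 2 unnecessary, and forms no compound outside the list (F0).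

**Further compounds**

F1 | step 9 | (1R,3RS)-3-(tert-butyldimethylsilyloxy)-1-[4-methoxy-3-(methoxymethoxy)phenyl]-3-[4,6-dimethoxy-3-(3-methylbut-2-enyl)-2-(trifluoromethanesulfonyloxy)phenyl]propan-1-ol | COCOc1cc([C@H](O)CC(O[Si](C)(C)C(C)(C)C)c2c(OC)cc(OC)c(CC=C(C)C)c2OS(=O)(=O)C(F)(F)F)ccc1OC
F2 | step 9 | (1R,3RS)-3-(tert-butyldimethylsilyloxy)-3-[2-hydroxy-4,6-dimethoxy-3-(3-methylbut-2-enyl)phenyl]-1-[4-methoxy-3-(methoxymethoxy)phenyl]propan-1-ol | COCOc1cc([C@H](O)CC(O[Si](C)(C)C(C)(C)C)c2c(OC)cc(OC)c(CC=C(C)C)c2O)ccc1OC
F3 | step 6 | tert-butyl{1-[4-methoxy-3-(methoxymethoxy)phenyl]ethenyloxy}dimethylsilane | C=C(O[Si](C)(C)C(C)(C)C)c1ccc(OC)c(OCOC)c1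
F0 | step 1 | none | none
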